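Rings against links.

    Z + D → Z.D (k1 = 0.43 L mol⁻¹ min⁻¹, Ea1 = 53.0 kJ mol⁻¹)
    Z + D → Q, rate k2*[Z] as long as [D] is above zero (k2 = 0.25 min⁻¹, Ea2 = 88.0 kJ mol⁻¹)
    Z + Z.D → Z.Z.D (k3 = 0.57 L mol⁻¹ min⁻¹, Ea3 = 63.0 kJ mol⁻¹)
    Z + J → Z.J (k4 = 95 L mol⁻¹ min⁻¹, Ea4 = 61.0 kJ mol⁻¹)
    D → L (k5 = 0.019 min⁻¹, Ea5 = 86.0 kJ mol⁻¹)
    (constants at 40 °C)

| flask | Z | D | J | temperature | time | remark |
|---|---|---|---|---|---|---|
| dawn | 0.22 M | 0.220 M (fed, over 2.5 h) | 4.40 mM | 40 °C | 6.0 h | all else is in the flask from the start; the feed brings no volume worth counting |
| summer | 0.22 M | 0.220 M | 4.40 mM | 40 °C | 6.0 h | everything together at the start |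
| spring | 0.22 M (fed, over 2.5 h) | 0.220 M | 4.40 mM |  | 6.0 h | the addition at 0 °C, then warmed to 40 °C; the feed brings no volume worth counting |
| winter | 0.22 M (fed, over 2.5 h) | 0.220 M | 4.40 mM | 40 °C | 6.0 h | all else is in the flask from the start; the feed brings no volume worth counting |

1. which flask leads in amount of Z.D, in percent of the Z charged ("all alike" within 1.5 percentage points) (dawn / summer / spring / winter / all alike)
2. how much Z.D is there at the end, in percent of the Z charged: dawn
3. how much Z.D is there at the end, in percent of the Z charged: summer
4. how much Z.D is there at the end, in percent of the Z charged: spring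
5. how much Z.D is there at the end, in percent of the Z charged: winter

- percentages count the Z that a species holds: one Z.Z.D counts as two
- all constants are for 40 °C and move with temperature by the activation energies

I carry the ring-to-link ratio s, the selectivity factor of this flask: the ring constant over the link constant times the charge of D, 2.64 at 40 °C. With a fraction d of the D charge left, rings form s/d times as fast as links, however much Z stands, since Z enters both steps once. So the balance of D, with the L step set aside, gives the links made as d falls from full to nothing: 1 − s·ln(1 + 1/s), as a fraction of the D charge. A link made stays a Z.D or becomes a Z.Z.D.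

Temperature is the first setting. The ring step has the steeper activation energy, so s falls to 0.369 at 0 °C. For summer, warm throughout, I reckon 15.2% of links. The cold value of s reckons at 51.6%, and I expect spring, cold and then warm, to lie between the two.

Next comes who is fed. In dawn the ring step at full Z can take 37.5 times the feed of D, so I expect d to stay small and a trace of links. In winter D lives 52.6 min against L, shorter than the feed, so I expect D to go before the Z is in and late Z to turn Z.D into Z.Z.D, with no Z.D standing. In spring the same feed is cold, where that lifetime is 111 h. I commit to spring first, summer second.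

The forecast also names spring, saying “links are favoured” in the cold. It gives dawn 0.01%, summer 10.5% (9.3% to 11.8%), spring 20.3% (18.3% to 22.3%) and winter 0%. Its figures are Z.D standing at the end, while mine are links made, so the two differ for summer.

The flask gives spring in the lead with 20.6%, then summer 10.4%, dawn 0.0107% and winter 0%.

Spring holds 28.3% of links made after 6.00 h, counting Z.D plus half the Z.Z.D figure, which lies between 15.2% and 51.6%. At the end of its cold feed, after 2.50 h, spring holds 21.5% of links beside 9.63% of Q, and warm, at 2.55 h, spring uses Z in rings 9.3 times as fast as in links. The neighbour of spring with 0.13 M of D has s of 4.47 warm and 0.625 cold, so its bracket, per Z charged, runs from 5.76% to 23.8%. That neighbour made 15.1% of links, and 0.0102% stands as Z.D beside 30.1% in Z.Z.D.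

The numbers are those of an exercise; what happens was integrated by code.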